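**Plan**

- Retrosynthesis: the five methoxymethyl (MOM) ethers come off last. The indenone C2=C3 double bond is traced back to a trans-2,3-diarylindanone, and its C2–ring B bond is cut (ketone α-arylation) into a 3-arylindanone and an aryl bromide carrying rings A and B.
- The A–B bromide is cut at two bonds of ring A in one operation, the C6–O diaryl ether bond and the C1–carboxyl bond. Ring A carries the hydroxyl (C2), the ester carbon (C1) and the ether oxygen (C6) on three adjacent carbons, with the methyl (C4) meta to both oxygens. That is the pattern left when an O-nucleophile and a C-electrophile add across 3-(methoxymethoxy)-5-methylbenzyne.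
- The indanone is cut at C1–C7a (Parham acylation), C2–C3 (benzhydryl cation plus ketene acetal) and C3–ring D (aryllithium plus aldehyde).
- Forward: one aldehyde, 2-bromo-4-methoxy-6-(methoxymethoxy)benzaldehyde, is used twice, oxidised to the ring B phenol and elaborated to the indanone. Orcinol supplies ring A (aryne precursor) and ring D (aryllithium). The A–B ether is joined in step 9, the only ring built (the five-membered ring) closes in step 14, and the halves are united in step 15.
- Stereochemistry: the target has no stereocentre. The sp3 centres of the intermediates are racemic and are flattened by the dehydrogenation.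

Key step: step 9

Remark: free rotation about the aryl–indenone bonds is assumed, so the target is treated as achiral and compounds 24, 25, 27 and 28 are carried as racemates.

**Route**

Step 1
Reactants: 1 1-bromo-3,5-dimethoxybenzene
Product: 2 2-bromo-4,6-dimethoxybenzaldehyde
Conditions: POCl3, DMF, 0 to 90 °C; then ice-water
Reagents that add atoms: N,N-dimethylformamide, CN(C)C=O (formyl carbon); water, O (carbonyl oxygen)
Why: Vilsmeier–Haack formylation should enter para to one methoxy group and ortho to the other, next to bromine, which fixes the carbon/ortho-oxygen/para-oxygen/ortho-bromine pattern needed by both ring B and the indenone benzo ring; the symmetrical 4-bromo-2,6-dimethoxy isomer is the expected minor by-product and should be removable by crystallisation.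

Step 2
Reactants: 2 2-bromo-4,6-dimethoxybenzaldehyde
Product: 3 2-bromo-6-hydroxy-4-methoxybenzaldehyde
Conditions: BCl3, CH2Cl2, −78 to 0 °C; aqueous work-up
Reagents that add atoms: none
Why: Chelation-controlled Lewis-acid ether cleavage: BCl3 bound between the aldehyde oxygen and the ortho methoxy group should cleave only that ether and leave the para methoxy group, which differentiates the two oxygens.

Step 3
Reactants: 3 2-bromo-6-hydroxy-4-methoxybenzaldehyde
Product: 4 2-bromo-4-methoxy-6-(methoxymethoxy)benzaldehyde
Conditions: MOMCl, i-Pr2NEt, CH2Cl2, 0 °C to rt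
Reagents that add atoms: chloromethyl methyl ether, COCCl
Why: O-alkylation of a phenol (acetal protection) is routine, and the MOM group chosen here is also the ortho-director and the final acid-labile mask used throughout the route.

Step 4
Reactants: 4 2-bromo-4-methoxy-6-(methoxymethoxy)benzaldehyde
Product: 6 2-bromo-4-methoxy-6-(methoxymethoxy)phenol, via aryl formate 5 (not isolated)
Conditions: mCPBA, CH2Cl2, 0 °C to rt; aq NaHCO3 wash; then Et3N (cat.), MeOH, rt
Reagents that add atoms: 3-chloroperoxybenzoic acid, OOC(=O)c1cccc(Cl)c1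
Why: Baeyer–Villiger (Dakin-type) oxidation of a benzaldehyde with ortho and para oxygen donors should proceed by aryl migration to the formate, whose methanolysis frees a phenol flanked by bromine and the MOM ether with no regiochemical ambiguity.

Step 5
Reactants: 7 orcinol (5-methylbenzene-1,3-diol)
Product: 8 3-(methoxymethoxy)-5-methylphenol
Conditions: NaH (1 equiv), MOMCl (1 equiv), DMF, 0 °C
Reagents that add atoms: chloromethyl methyl ether, COCCl
Why: Statistical mono-O-alkylation of a cheap symmetrical diol is acceptable here because mono-ether, bis-ether and diol differ enough in polarity to be separated and the diol can be recycled.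

Step 6
Reactants: 8 3-(methoxymethoxy)-5-methylphenol
Product: 9 3-(methoxymethoxy)-5-methylphenyl N-isopropylcarbamate
Conditions: i-PrNCO, Et3N (cat.), CH2Cl2, rt
Reagents that add atoms: isopropyl isocyanate, CC(C)N=C=O
Why: Base-catalysed addition of a phenol to an isocyanate (carbamoylation) installs a strong ortho-directing group that can later be removed under mild amine conditions.

Step 7
Reactants: 9 3-(methoxymethoxy)-5-methylphenyl N-isopropylcarbamate
Product: 13 3-(methoxymethoxy)-5-methyl-2-(trimethylsilyl)phenyl N-isopropylcarbamate, via N-silyl carbamate 10 (not isolated), via ortho-lithiated N-silyl carbamate 11 (not isolated), via N-silyl C-silyl carbamate 12 (not isolated)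
Conditions: TMEDA, TBSOTf, Et2O, 0 °C to rt; then TMEDA, n-BuLi, −78 °C; TMSCl, −78 °C to rt; aq citric acid
Reagents that add atoms: chlorotrimethylsilane, C[Si](C)(C)Cl
Why: Directed ortho-metalation: with the N–H masked in situ as the N-silyl carbamate, the carbamate and the MOM ether together should direct lithiation to the one carbon between them, and the silyl quench followed by mild hydrolysis of the N–Si bond gives the ortho-silyl carbamate.

Step 8
Reactants: 13 3-(methoxymethoxy)-5-methyl-2-(trimethylsilyl)phenyl N-isopropylcarbamate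
Product: 15 3-(methoxymethoxy)-5-methyl-2-(trimethylsilyl)phenyl trifluoromethanesulfonate, via ortho-silylphenol 14 (not isolated)
Conditions: DBU, Et2NH, MeCN, 40 °C; then PhNTf2, rt
Reagents that add atoms: N-phenylbis(trifluoromethanesulfonimide), O=S(=O)(N(c1ccccc1)S(=O)(=O)C(F)(F)F)C(F)(F)F
Why: Base-induced carbamate cleavage (loss of isopropyl isocyanate, scavenged by Et2NH as a urea) followed by O-sulfonylation of the phenoxide in the same flask gives the ortho-silylaryl triflate without exposing the acid-sensitive arylsilane or the MOM ether to acid.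

Step 9
Reactants: 6 2-bromo-4-methoxy-6-(methoxymethoxy)phenol; 15 3-(methoxymethoxy)-5-methyl-2-(trimethylsilyl)phenyl trifluoromethanesulfonate; 16 carbon dioxide
Product: 20 2-[2-bromo-4-methoxy-6-(methoxymethoxy)phenoxy]-6-(methoxymethoxy)-4-methylbenzoic acid, via potassium phenoxide 17 (not isolated), via aryne 18 (not isolated), via aryl anion 19 (not isolated)
Conditions: 6 (1.3 equiv), KH, THF, 0 °C; then 18-crown-6, KF, CO2 (1 atm), slow addition of 15 (1.0 equiv), 0 °C to rt; then 1 M HCl to pH 3, 0 °C
Reagents that add atoms: none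
Why: Proposed new method: fluoride removes the trimethylsilyl group of 15 and triflate departs to give aryne 18, whose triple bond is distorted by the inductively withdrawing methoxymethoxy group so that the pre-formed phenoxide 17 attacks the carbon meta to that group (new aryl ether C–O bond) and the charge develops at the carbon between the two oxygens, where aryl anion 19 is carboxylated by dissolved CO2 (new ring A–carboxyl C–C bond). The closest known reactions are the three-component coupling of arynes, amines and CO2 to anthranilic acids and the fluoride-mediated O-arylation of hindered phenols with ortho-silylaryl triflates; the new element is a phenoxide as the nucleophile in the carboxylative version. No ring closes and no stereocentre is formed. Regioselectivity of the aryne addition is secured by the 3-oxygen substituent, the 5-methyl group being remote from both aryne carbons, and carboxylation should outrun protonation because the phenoxide is made beforehand with KH so that no O–H acid remains, the solvent is THF rather than acetonitrile, and the solution is kept saturated with CO2. Reversible carbonate formation between phenoxide and CO2 should only lower the concentration of free phenoxide, as carbamate formation does in the amine case, and the ring B bromide is expected to survive because the potassium aryl anion is captured by CO2 faster than it can exchange with the halide. Keeping 15 as the limiting component should prevent the product carboxylate from being arylated in turn.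

Step 10
Reactants: 20 2-[2-bromo-4-methoxy-6-(methoxymethoxy)phenoxy]-6-(methoxymethoxy)-4-methylbenzoic acid
Product: 21 methyl 2-[2-bromo-4-methoxy-6-(methoxymethoxy)phenoxy]-6-(methoxymethoxy)-4-methylbenzoate
Conditions: MeI, K2CO3, DMF, rt
Reagents that add atoms: iodomethane, CI
Why: SN2 O-alkylation of the carboxylate takes place at oxygen remote from the ring and is therefore insensitive to the two ortho substituents that would block a Fischer esterification.

Step 11
Reactants: 7 orcinol (5-methylbenzene-1,3-diol)
Product: 22 1,3-bis(methoxymethoxy)-5-methylbenzene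
Conditions: NaH (2.5 equiv), MOMCl (2.5 equiv), DMF, 0 °C to rt
Reagents that add atoms: chloromethyl methyl ether, COCCl
Why: Exhaustive O-alkylation of both phenols gives the bis-acetal whose C2–H, flanked by two directing groups, is set up for lithiation.

Step 12
Reactants: 22 1,3-bis(methoxymethoxy)-5-methylbenzene; 4 2-bromo-4-methoxy-6-(methoxymethoxy)benzaldehyde
Product: 24 [2,6-bis(methoxymethoxy)-4-methylphenyl][2-bromo-4-methoxy-6-(methoxymethoxy)phenyl]methanol (racemic), via aryllithium 23 (not isolated)
Conditions: n-BuLi, THF, 0 °C; then 4, −78 to 0 °C; aq NH4Cl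
Reagents that add atoms: none
Why: Directed ortho-metalation between the two acetal oxygens followed by 1,2-addition of the aryllithium to the aldehyde attaches ring D through its doubly flanked carbon, and bromine–lithium exchange with 4 should not compete because the doubly chelated aryllithium 23 is the more stable organolithium.

Step 13
Reactants: 24 [2,6-bis(methoxymethoxy)-4-methylphenyl][2-bromo-4-methoxy-6-(methoxymethoxy)phenyl]methanol
Product: 25 methyl 3-[2,6-bis(methoxymethoxy)-4-methylphenyl]-3-[2-bromo-4-methoxy-6-(methoxymethoxy)phenyl]propanoate (racemic)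
Conditions: tert-butyl[(1-methoxyethenyl)oxy]dimethylsilane (2 equiv), TMSOTf (5 mol%), CH2Cl2, −78 °C; Et3N quench
Reagents that add atoms: tert-butyl[(1-methoxyethenyl)oxy]dimethylsilane, C=C(OC)O[Si](C)(C)C(C)(C)C
Why: SN1 (Mukaiyama-type) alkylation: the benzhydrol, stabilised by ortho and para oxygen donors on both rings, should ionise with catalytic silyl triflate at low temperature and be captured at the unhindered CH2 terminus of the ketene silyl acetal, which also scavenges any free acid so that the aryl MOM ethers persist.

Step 14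
Reactants: 25 methyl 3-[2,6-bis(methoxymethoxy)-4-methylphenyl]-3-[2-bromo-4-methoxy-6-(methoxymethoxy)phenyl]propanoate
Product: 27 3-[2,6-bis(methoxymethoxy)-4-methylphenyl]-6-methoxy-4-(methoxymethoxy)-2,3-dihydro-1H-inden-1-one (racemic), via aryllithium 26 (not isolated)
Conditions: t-BuLi (2.05 equiv), THF, −100 to −78 °C; aq NH4Cl
Reagents that add atoms: none
Why: Parham cyclization: bromine–lithium exchange with t-BuLi is faster than ester attack or ring deprotonation, the aryllithium is acylated intramolecularly by the methyl ester (5-exo-trig closure of the five-membered ring at C1–C7a), and the tetrahedral lithium alkoxide should persist at low temperature so that the ketone appears only on work-up.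

Step 15
Reactants: 27 3-[2,6-bis(methoxymethoxy)-4-methylphenyl]-6-methoxy-4-(methoxymethoxy)-2,3-dihydro-1H-inden-1-one; 21 methyl 2-[2-bromo-4-methoxy-6-(methoxymethoxy)phenoxy]-6-(methoxymethoxy)-4-methylbenzoate
Product: 28 trans-3-[2,6-bis(methoxymethoxy)-4-methylphenyl]-6-methoxy-2-{5-methoxy-2-[2-(methoxycarbonyl)-3-(methoxymethoxy)-5-methylphenoxy]-3-(methoxymethoxy)phenyl}-4-(methoxymethoxy)-2,3-dihydro-1H-inden-1-one (racemic)
Conditions: Pd2(dba)3 (2.5 mol%), XPhos (6 mol%), K3PO4, toluene, 100 °C
Reagents that add atoms: none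
Why: Palladium-catalysed ketone α-arylation: zerovalent palladium with a bulky biarylphosphine inserts into the C–Br bond, the potassium enolate of the indanone displaces bromide and reductive elimination forms the C2–aryl bond, the phosphate base sparing the shielded methyl ester and the new aryl group settling trans to the C3 aryl under the equilibrating basic conditions.

Step 16
Reactants: 28 trans-2,3-diarylindanone (as named in step 15)
Product: 29 3-[2,6-bis(methoxymethoxy)-4-methylphenyl]-6-methoxy-2-{5-methoxy-2-[2-(methoxycarbonyl)-3-(methoxymethoxy)-5-methylphenoxy]-3-(methoxymethoxy)phenyl}-4-(methoxymethoxy)-1H-inden-1-one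
Conditions: DDQ (2 equiv), 1,4-dioxane, 90 °C
Reagents that add atoms: none
Why: Quinone dehydrogenation of an α,β-diaryl ketone: hydride abstraction from the doubly benzylic C3–H (or from the enol) and loss of the C2 proton should give the fully conjugated indenone, removing both sp3 centres.

Step 17
Reactants: 29 penta-MOM indenone (as named in step 16)
Product: 30 Ascomindone B, methyl 2-{2-[3-(2,6-dihydroxy-4-methylphenyl)-4-hydroxy-6-methoxy-1-oxo-1H-inden-2-yl]-6-hydroxy-4-methoxyphenoxy}-6-hydroxy-4-methylbenzoate
Conditions: 3 M HCl in MeOH, 45 °C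
Reagents that add atoms: none
Why: Acid-catalysed acetal cleavage removes all five MOM groups at once, while methanol as solvent makes any ester exchange degenerate and the two aryl methyl ethers, the diaryl ether and the indenone are inert to these conditions.

**Compound list**

1 | 1-bromo-3,5-dimethoxybenzene | COc1cc(OC)cc(Br)c1 | starting material
2 | 2-bromo-4,6-dimethoxybenzaldehyde | O=Cc1c(Br)cc(OC)cc1OC | intermediate
3 | 2-bromo-6-hydroxy-4-methoxybenzaldehyde | O=Cc1c(Br)cc(OC)cc1O | intermediate
4 | 2-bromo-4-methoxy-6-(methoxymethoxy)benzaldehyde | O=Cc1c(Br)cc(OC)cc1OCOC | intermediate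
5 | 2-bromo-4-methoxy-6-(methoxymethoxy)phenyl formate | O=COc1c(Br)cc(OC)cc1OCOC | intermediate
6 | 2-bromo-4-methoxy-6-(methoxymethoxy)phenol | COCOc1cc(OC)cc(Br)c1O | intermediate
7 | orcinol (5-methylbenzene-1,3-diol) | Cc1cc(O)cc(O)c1 | starting material
8 | 3-(methoxymethoxy)-5-methylphenol | COCOc1cc(C)cc(O)c1 | intermediate
9 | 3-(methoxymethoxy)-5-methylphenyl N-isopropylcarbamate | CC(C)NC(=O)Oc1cc(C)cc(OCOC)c1 | intermediate
10 | 3-(methoxymethoxy)-5-methylphenyl N-(tert-butyldimethylsilyl)-N-isopropylcarbamate | CC(C)N(C(=O)Oc1cc(C)cc(OCOC)c1)[Si](C)(C)C(C)(C)C | intermediate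
11 | 2-lithio-3-(methoxymethoxy)-5-methylphenyl N-(tert-butyldimethylsilyl)-N-isopropylcarbamate | CC(C)N(C(=O)Oc1cc(C)cc(OCOC)c1[Li])[Si](C)(C)C(C)(C)C | intermediate
12 | 3-(methoxymethoxy)-5-methyl-2-(trimethylsilyl)phenyl N-(tert-butyldimethylsilyl)-N-isopropylcarbamate | CC(C)N(C(=O)Oc1cc(C)cc(OCOC)c1[Si](C)(C)C)[Si](C)(C)C(C)(C)C | intermediate
13 | 3-(methoxymethoxy)-5-methyl-2-(trimethylsilyl)phenyl N-isopropylcarbamate | CC(C)NC(=O)Oc1cc(C)cc(OCOC)c1[Si](C)(C)C | intermediate
14 | 3-(methoxymethoxy)-5-methyl-2-(trimethylsilyl)phenol | COCOc1cc(C)cc(O)c1[Si](C)(C)C | intermediate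
15 | 3-(methoxymethoxy)-5-methyl-2-(trimethylsilyl)phenyl trifluoromethanesulfonate | COCOc1cc(C)cc(OS(=O)(=O)C(F)(F)F)c1[Si](C)(C)C | intermediate
16 | carbon dioxide | O=C=O | starting material
17 | potassium 2-bromo-4-methoxy-6-(methoxymethoxy)phenoxide | [K+].[O-]c1c(Br)cc(OC)cc1OCOC | intermediate
18 | 3-(methoxymethoxy)-5-methylbenzyne | COCOC1=CC(C)=CC#C1 | intermediate
19 | potassium 2-[2-bromo-4-methoxy-6-(methoxymethoxy)phenoxy]-6-(methoxymethoxy)-4-methylbenzen-1-ide | [K+].COCOc1cc(C)cc(Oc2c(OCOC)cc(OC)cc2Br)[c-]1 | intermediate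
20 | 2-[2-bromo-4-methoxy-6-(methoxymethoxy)phenoxy]-6-(methoxymethoxy)-4-methylbenzoic acid | OC(=O)c1c(OCOC)cc(C)cc1Oc1c(OCOC)cc(OC)cc1Br | intermediate
21 | methyl 2-[2-bromo-4-methoxy-6-(methoxymethoxy)phenoxy]-6-(methoxymethoxy)-4-methylbenzoate | COC(=O)c1c(OCOC)cc(C)cc1Oc1c(OCOC)cc(OC)cc1Br | intermediate
22 | 1,3-bis(methoxymethoxy)-5-methylbenzene | COCOc1cc(C)cc(OCOC)c1 | intermediate
23 | [2,6-bis(methoxymethoxy)-4-methylphenyl]lithium | [Li]c1c(OCOC)cc(C)cc1OCOC | intermediate
24 | [2,6-bis(methoxymethoxy)-4-methylphenyl][2-bromo-4-methoxy-6-(methoxymethoxy)phenyl]methanol (racemic) | OC(c1c(OCOC)cc(C)cc1OCOC)c1c(Br)cc(OC)cc1OCOC | intermediate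
25 | methyl 3-[2,6-bis(methoxymethoxy)-4-methylphenyl]-3-[2-bromo-4-methoxy-6-(methoxymethoxy)phenyl]propanoate (racemic) | COC(=O)CC(c1c(OCOC)cc(C)cc1OCOC)c1c(Br)cc(OC)cc1OCOC | intermediate
26 | methyl 3-[2,6-bis(methoxymethoxy)-4-methylphenyl]-3-[2-lithio-4-methoxy-6-(methoxymethoxy)phenyl]propanoate (racemic) | COC(=O)CC(c1c(OCOC)cc(C)cc1OCOC)c1c([Li])cc(OC)cc1OCOC | intermediate
27 | 3-[2,6-bis(methoxymethoxy)-4-methylphenyl]-6-methoxy-4-(methoxymethoxy)-2,3-dihydro-1H-inden-1-one (racemic) | O=C1CC(c2c(OCOC)cc(C)cc2OCOC)c2c(OCOC)cc(OC)cc21 | intermediate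
28 | trans-3-[2,6-bis(methoxymethoxy)-4-methylphenyl]-6-methoxy-2-{5-methoxy-2-[2-(methoxycarbonyl)-3-(methoxymethoxy)-5-methylphenoxy]-3-(methoxymethoxy)phenyl}-4-(methoxymethoxy)-2,3-dihydro-1H-inden-1-one (racemic; one enantiomer drawn) | COC(=O)c1c(OCOC)cc(C)cc1Oc1c(OCOC)cc(OC)cc1[C@@H]1[C@@H](c2c(OCOC)cc(C)cc2OCOC)c2c(OCOC)cc(OC)cc2C1=O | intermediate
29 | 3-[2,6-bis(methoxymethoxy)-4-methylphenyl]-6-methoxy-2-{5-methoxy-2-[2-(methoxycarbonyl)-3-(methoxymethoxy)-5-methylphenoxy]-3-(methoxymethoxy)phenyl}-4-(methoxymethoxy)-1H-inden-1-one | COC(=O)c1c(OCOC)cc(C)cc1Oc1c(OCOC)cc(OC)cc1C1=C(c2c(OCOC)cc(C)cc2OCOC)c2c(OCOC)cc(OC)cc2C1=O | intermediate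
30 | Ascomindone B | COC(=O)c1c(O)cc(C)cc1Oc1c(O)cc(OC)cc1C1=C(c2c(O)cc(C)cc2O)c2c(O)cc(OC)cc2C1=O | target

**Step count**

Total: 17 steps. Longest linear sequence: 9 steps (for example steps 1–4, 9, 10, 15–17; the sequences 5–10, 15–17 and 1–3, 12–17 are equally long).

**Steps most likely to fail**

Step 9 (three-component aryne coupling). Protonation of the aryl anion may outpace carboxylation, the phenoxide may be held back as its carbonate and attack the aryne through a carbonate oxygen, or the product carboxylate may be arylated. The fallback replaces the aryne by a carboxylate-assisted Ullmann ether synthesis. Commercial 3-bromo-5-methylphenol would be protected (MOMCl, i-Pr2NEt) as 1-bromo-3-(methoxymethoxy)-5-methylbenzene F1. Deprotonation with LiN(i-Pr)2 in THF at −78 °C, at the carbon between bromine and the acetal oxygen, would give [2-bromo-6-(methoxymethoxy)-4-methylphenyl]lithium F2, and CO2 would carboxylate it to 2-bromo-6-(methoxymethoxy)-4-methylbenzoic acid F3. Copper-catalysed coupling of F3 with phenol 6 (CuI, K2CO3, DMF, 100 °C) should then follow; the ortho-carboxylate activates the ring A bromide and the ring B bromide should stay untouched. The fallback sets out from phenol 6 and rejoins the route at acid 20.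

Step 15 (α-arylation). Steric crowding around C2 may stop transmetalation or reductive elimination, and the arylpalladium species may instead cyclise onto ring A by C–H arylation to a dibenzofuran. The fallback makes the C2–aryl bond by Suzuki–Miyaura coupling at the indenone oxidation level:
- Indanone 27 would be dehydrogenated (IBX, DMSO, 70 °C) to 3-[2,6-bis(methoxymethoxy)-4-methylphenyl]-6-methoxy-4-(methoxymethoxy)-1H-inden-1-one F4.
- α-Iodination (I2, pyridine, CH2Cl2) would give 3-[2,6-bis(methoxymethoxy)-4-methylphenyl]-2-iodo-6-methoxy-4-(methoxymethoxy)-1H-inden-1-one F5.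
- Bromide 21 would be converted by Miyaura borylation (Pd(dppf)Cl2, B2pin2, KOAc, dioxane, 90 °C) into methyl 2-[4-methoxy-2-(methoxymethoxy)-6-(4,4,5,5-tetramethyl-1,3,2-dioxaborolan-2-yl)phenoxy]-6-(methoxymethoxy)-4-methylbenzoate F6.
- Coupling of F5 with F6 (Pd(dppf)Cl2, K3PO4, dioxane/water, 80 °C) would give indenone 29 directly.

The fallback sets out from 27 and 21 and rejoins the route at 29, so that steps 15 and 16 are both bypassed.

Step 13 (cation alkylation). Ionisation may be accompanied by loss or participation of the ortho MOM ethers (ring closure of an acetal oxygen onto the cation), or the crowded cation may be captured too slowly. The fallback forms the same C2–C3 bond under basic conditions by conjugate addition: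
- Aldehyde 4 would be condensed with Meldrum's acid (Knoevenagel, piperidinium acetate, EtOH, rt) to 5-{[2-bromo-4-methoxy-6-(methoxymethoxy)phenyl]methylidene}-2,2-dimethyl-1,3-dioxane-4,6-dione F7.
- Aryllithium 23 would be added to this strongly electrophilic alkene in THF at −78 °C to give 5-{[2,6-bis(methoxymethoxy)-4-methylphenyl][2-bromo-4-methoxy-6-(methoxymethoxy)phenyl]methyl}-2,2-dimethyl-1,3-dioxane-4,6-dione F8.
- Heating in MeOH/pyridine would open the dioxanedione to the malonic half ester 2-(methoxycarbonyl)-3-[2,6-bis(methoxymethoxy)-4-methylphenyl]-3-[2-bromo-4-methoxy-6-(methoxymethoxy)phenyl]propanoic acid F9, which decarboxylates in the same flask to ester 25.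

The fallback sets out from 4 and 23 and rejoins the route at 25.

**Further compounds**

F1 | step 9 | 1-bromo-3-(methoxymethoxy)-5-methylbenzene | COCOc1cc(C)cc(Br)c1
F2 | step 9 | [2-bromo-6-(methoxymethoxy)-4-methylphenyl]lithium | [Li]c1c(Br)cc(C)cc1OCOC
F3 | step 9 | 2-bromo-6-(methoxymethoxy)-4-methylbenzoic acid | OC(=O)c1c(Br)cc(C)cc1OCOC
F4 | step 15 | 3-[2,6-bis(methoxymethoxy)-4-methylphenyl]-6-methoxy-4-(methoxymethoxy)-1H-inden-1-one | O=C1C=C(c2c(OCOC)cc(C)cc2OCOC)c2c(OCOC)cc(OC)cc21
F5 | step 15 | 3-[2,6-bis(methoxymethoxy)-4-methylphenyl]-2-iodo-6-methoxy-4-(methoxymethoxy)-1H-inden-1-one | O=C1C(I)=C(c2c(OCOC)cc(C)cc2OCOC)c2c(OCOC)cc(OC)cc21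
F6 | step 15 | methyl 2-[4-methoxy-2-(methoxymethoxy)-6-(4,4,5,5-tetramethyl-1,3,2-dioxaborolan-2-yl)phenoxy]-6-(methoxymethoxy)-4-methylbenzoate | COC(=O)c1c(OCOC)cc(C)cc1Oc1c(OCOC)cc(OC)cc1B1OC(C)(C)C(C)(C)O1
F7 | step 13 | 5-{[2-bromo-4-methoxy-6-(methoxymethoxy)phenyl]methylidene}-2,2-dimethyl-1,3-dioxane-4,6-dione | CC1(C)OC(=O)C(=Cc2c(Br)cc(OC)cc2OCOC)C(=O)O1
F8 | step 13 | 5-{[2,6-bis(methoxymethoxy)-4-methylphenyl][2-bromo-4-methoxy-6-(methoxymethoxy)phenyl]methyl}-2,2-dimethyl-1,3-dioxane-4,6-dione (racemic) | CC1(C)OC(=O)C(C(c2c(OCOC)cc(C)cc2OCOC)c2c(Br)cc(OC)cc2OCOC)C(=O)O1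
F9 | step 13 | 2-(methoxycarbonyl)-3-[2,6-bis(methoxymethoxy)-4-methylphenyl]-3-[2-bromo-4-methoxy-6-(methoxymethoxy)phenyl]propanoic acid (racemic mixture of diastereomers) | COC(=O)C(C(=O)O)C(c1c(OCOC)cc(C)cc1OCOC)c1c(Br)cc(OC)cc1OCOC
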